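The C8=C17 and C14=C15 methylenes, the C12=C13 alkene and the C11–C12 bond are removed first; the C8‑oxygenated, C9‑acyl decalin that remains is cut at C5–C10 and C8–C9 in one [4+2] step, and the open chain at C3–C4 (malonate alkylation), C9–C11/C10–C20 (carboalumination–acylation) and C6=C7 (metathesis).
Enabling feature: ring B (C5–C10) holds the C5–C10 and C8–C9 bonds, flanked by the methyl‑bearing C10, a C9 with a one‑carbon branch (C11) and an oxidisable C8; a C9=C10 enoyl dienophile and a C5=C6–C7=C8–O diene, linked by C1–C4 through the symmetric quaternary C4, map onto rings B and A.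
Forward: alkylation of allylmalonate builds C4 with both arms; reduction, silylation, carboalumination–acylation (E‑C9=C10 with C20), auxiliary attachment, cross‑metathesis and dienol silylation give the triene; one cycloaddition closes ring B and, through the tether, ring A.
Then: hydrogenation of C6=C7, auxiliary removal, C11→C12 homologation, two Wittig reactions (12E,14‑diene), desilylation, diacetylation, C8 oxidation and methylenation.
Stereochemistry: C9 from the (R)‑4‑benzyloxazolidinone in its aluminium chelate; C10 and C5 relative to C9 from the E‑dienophile and the endo, trans‑fusing transition state; 12E from a stabilised ylide; C4 needs no control.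

Key step: step 9

Remark: labdane numbering is used throughout (ring A = C1–C5/C10, ring B = C5–C10, C17 on C8, C18/C19 on C4, C20 on C10); the target SMILES is read as the (5S,9R,10S) isomer; TBS = tert‑butyldimethylsilyl, TIPS = triisopropylsilyl; it is assumed that a minor 7Z isomer of the silyl dienol ether, if formed, does not cyclise and is removed after step 9.

Step 1
Reactants: 1 diethyl allylmalonate; 2 5-chloropent-1-yne
Product: 3 diethyl 2-allyl-2-(pent-4-yn-1-yl)malonate
Conditions: NaH, DMF, 0 °C; then 2, NaI (cat.), 70 °C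
Reagents that add atoms: none
Why: Malonate alkylation (SN2) – the sodium enolate of 1 displaces the primary halide (iodide formed in situ by Finkelstein exchange) and creates the future quaternary C4 with two identical ester arms, so no stereocentre arises.

Step 2
Reactants: 3 diethyl 2-allyl-2-(pent-4-yn-1-yl)malonate
Product: 4 2-allyl-2-(pent-4-yn-1-yl)propane-1,3-diol
Conditions: LiAlH4, THF, 0 °C → rt
Reagents that add atoms: none
Why: Hydride reduction of both esters to the 1,3-diol; the isolated alkene and the terminal alkyne are inert to LiAlH4 at this temperature.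

Step 3
Reactants: 4 2-allyl-2-(pent-4-yn-1-yl)propane-1,3-diol
Product: 5 4,4-bis[(triisopropylsilyloxy)methyl]non-1-en-8-yne
Conditions: TIPSOTf, 2,6-lutidine, CH2Cl2, 0 °C → rt
Reagents that add atoms: triisopropylsilyl triflate, CC(C)[Si](OS(=O)(=O)C(F)(F)F)(C(C)C)C(C)C
Why: Silyl ether formation with a silyl triflate and a hindered base protects both neopentyl hydroxyls as TIPS ethers, which are poor Lewis bases and should pass the organoaluminium, hydroxide and dilute-acid steps up to step 17.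

Step 4
Reactants: 5 4,4-bis[(triisopropylsilyloxy)methyl]non-1-en-8-yne
Product: 7 methyl (2E)-3-methyl-7,7-bis[(triisopropylsilyloxy)methyl]deca-2,9-dienoate, via alkenyldimethylalane 6 (not isolated)
Conditions: Me3Al, Cp2ZrCl2 (cat.), CH2Cl2, 0 °C → rt; then ClCO2Me, rt; aq. HCl work-up
Reagents that add atoms: trimethylaluminium, C[Al](C)C; methyl chloroformate, COC(=O)Cl
Why: Negishi zirconium-catalysed carboalumination adds methyl and aluminium syn across the terminal alkyne with aluminium at the terminus (the monosubstituted alkene does not react under Cp2ZrCl2 catalysis), and acylation of the alkenylalane by the chloroformate with retention gives the trisubstituted E-enoate in which the C20 methyl is cis to C11.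

Step 5
Reactants: 7 methyl (2E)-3-methyl-7,7-bis[(triisopropylsilyloxy)methyl]deca-2,9-dienoate
Product: 8 (2E)-3-methyl-7,7-bis[(triisopropylsilyloxy)methyl]deca-2,9-dienoic acid
Conditions: LiOH, THF/MeOH/H2O, 45 °C; then aq. HCl to pH 3
Reagents that add atoms: lithium hydroxide, [Li+].[OH-]
Why: Ester saponification; TIPS ethers tolerate aqueous hydroxide and the geometry of the trisubstituted alkene is not touched.

Step 6
Reactants: 8 (2E)-3-methyl-7,7-bis[(triisopropylsilyloxy)methyl]deca-2,9-dienoic acid; 9 (R)-4-benzyl-2-oxazolidinone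
Product: 11 (R)-4-benzyl-3-[(2E)-3-methyl-7,7-bis(TIPS-oxymethyl)deca-2,9-dienoyl]oxazolidin-2-one, via mixed pivalic anhydride 10 (not isolated)
Conditions: PivCl, Et3N, THF, −20 °C; then LiCl, 9, −20 °C → rt
Reagents that add atoms: pivaloyl chloride, CC(C)(C)C(=O)Cl (its atoms remain only in intermediate 10)
Why: N-acylation of the oxazolidinone through the mixed pivalic anhydride under LiCl/Et3N activation, the hindered pivaloyl carbonyl steering attack to the enoyl carbonyl.

Step 7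
Reactants: 11 (R)-4-benzyl-3-[(2E)-3-methyl-7,7-bis(TIPS-oxymethyl)deca-2,9-dienoyl]oxazolidin-2-one; 12 (E)-crotonaldehyde
Product: 13 (R)-4-benzyl-3-[(2E,9E)-3-methyl-11-oxo-7,7-bis(TIPS-oxymethyl)undeca-2,9-dienoyl]oxazolidin-2-one
Conditions: second-generation Grubbs catalyst (H2IMes)(PCy3)Cl2Ru=CHPh (cat.), 12 (excess), CH2Cl2, 40 °C
Reagents that add atoms: none
Why: Olefin cross-metathesis of the monosubstituted allyl alkene with excess crotonaldehyde gives the E-enal under thermodynamic control, while the trisubstituted, electron-poor enimide alkene does not take part.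

Step 8
Reactants: 13 (R)-4-benzyl-3-[(2E,9E)-3-methyl-11-oxo-7,7-bis(TIPS-oxymethyl)undeca-2,9-dienoyl]oxazolidin-2-one
Product: 14 (R)-4-benzyl-3-[(2E,8E,10E)-11-(TBS-oxy)-3-methyl-7,7-bis(TIPS-oxymethyl)undeca-2,8,10-trienoyl]oxazolidin-2-one
Conditions: TBSOTf, Et3N, CH2Cl2, −78 → 0 °C; filtration through Et3N-deactivated silica
Reagents that add atoms: tert-butyldimethylsilyl triflate, CC(C)(C)[Si](C)(C)OS(=O)(=O)C(F)(F)F
Why: Soft γ-enolisation (silyl dienol ether formation) of the E-enal through its s-trans conformer should give the 1-silyloxy-1,3-diene with C5=C6 E and mainly C7=C8 E, the aldehyde being silylated far faster than the imide.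

Step 9
Reactants: 14 (R)-4-benzyl-3-[(2E,8E,10E)-11-(TBS-oxy)-3-methyl-7,7-bis(TIPS-oxymethyl)undeca-2,8,10-trienoyl]oxazolidin-2-one
Product: 15 (R)-4-benzyl-3-[(5S,8R,9S,10R)-8-(TBS-oxy)-18,19-bis(TIPS-oxy)-12,13,14,15,16,17-hexanorlabd-6-en-11-oyl]oxazolidin-2-one
Conditions: Me2AlCl (2 equiv), CH2Cl2, −30 → 0 °C; then cold 1 M HCl
Reagents that add atoms: none
Why: Excess Me2AlCl converts the imide into the cationic two-point aluminium chelate with the enoyl unit locked s-cis (the C20 methyl, cis to the carbonyl, excludes the s-trans form), and the tethered silyloxydiene then adds across C9=C10 in a normal-electron-demand, concerted but asynchronous [4+2] cycloaddition in which C5–C10 bonding runs ahead of C8–C9 bonding. The closest known reaction type is the Me2AlCl-promoted intramolecular Diels–Alder reaction of 2,8,10-undecatrienoyl oxazolidinones to trans-fused octalins; the extra β-methyl group makes this a less reactive case, which the electron-rich diene and the gem-disubstituted C4 (Thorpe–Ingold effect) are meant to offset. Ring B (C5–C6–C7–C8–C9–C10) closes as the new cyclohexene by the [4+2] union itself, and ring A (C10–C1–C2–C3–C4–C5) closes in the same event as a six-membered carbocycle through the C1–C4 tether between dienophile carbon C10 and diene carbon C5. C9 is set by the auxiliary, whose benzyl group covers the Cα-Si face of the chelate so that C8 bonds to the Cα-Re face; C10 follows from the E geometry of the dienophile (C11 and C20 stay cis in the suprafacial addition); C5 follows from the endo transition state (imide carbonyl under the diene, chair-like tether), which gives the trans ring fusion; C8 follows from the E silyloxy terminus, which ends cis to C11. The step needs Re-face and endo selectivity, secured by chelation plus the benzyl shield and by the E,E,E geometry of the triene, while the regiochemistry is fixed by the tether and agrees with the electronic preference (nucleophilic C5 to electrophilic C10). A stepwise Mukaiyama–Michael addition followed by closure of the aluminium enolate onto the silyloxocarbenium ion would lead to the same adduct, and C4 with its two identical arms adds no stereochemical issue.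

Step 10
Reactants: 15 (R)-4-benzyl-3-[(5S,8R,9S,10R)-8-(TBS-oxy)-18,19-bis(TIPS-oxy)-12,13,14,15,16,17-hexanorlabd-6-en-11-oyl]oxazolidin-2-one
Product: 16 (R)-4-benzyl-3-[(5S,8R,9S,10R)-8-(TBS-oxy)-18,19-bis(TIPS-oxy)-12,13,14,15,16,17-hexanorlabdan-11-oyl]oxazolidin-2-one
Conditions: H2 (1 atm), PtO2 (cat.), EtOAc, rt
Reagents that add atoms: none
Why: Heterogeneous catalytic hydrogenation saturates the cis-disubstituted C6=C7 bond without creating a stereocentre, platinum dioxide in a neutral solvent being chosen to limit hydrogenolysis of the allylic silyl ether.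

Step 11
Reactants: 16 (R)-4-benzyl-3-[(5S,8R,9S,10R)-8-(TBS-oxy)-18,19-bis(TIPS-oxy)-12,13,14,15,16,17-hexanorlabdan-11-oyl]oxazolidin-2-one
Product: 17 (5S,8R,9R,10R)-8-(TBS-oxy)-18,19-bis(TIPS-oxy)-12,13,14,15,16,17-hexanorlabdan-11-ol
Conditions: LiBH4, H2O (1 equiv), Et2O, 0 °C → rt
Reagents that add atoms: none
Why: Reductive cleavage of the N-acyloxazolidinone (hydride attack at the exocyclic carbonyl, then reduction of the released aldehyde) gives the C11 alcohol and returns the auxiliary, the silyl ethers being inert.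

Step 12
Reactants: 17 (5S,8R,9R,10R)-8-(TBS-oxy)-18,19-bis(TIPS-oxy)-12,13,14,15,16,17-hexanorlabdan-11-ol
Product: 18 (5S,8R,9S,10R)-8-(TBS-oxy)-18,19-bis(TIPS-oxy)-12,13,14,15,16,17-hexanorlabdan-11-al
Conditions: Dess–Martin periodinane, pyridine, CH2Cl2, rt
Reagents that add atoms: none
Why: Dess–Martin oxidation of the primary alcohol under buffered, non-epimerising conditions, with the equatorial C9 substituent being the thermodynamically favoured arrangement in any case.

Step 13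
Reactants: 18 (5S,8R,9S,10R)-8-(TBS-oxy)-18,19-bis(TIPS-oxy)-12,13,14,15,16,17-hexanorlabdan-11-al
Product: 19 (5S,8R,9S,10R)-12-methoxy-8-(TBS-oxy)-18,19-bis(TIPS-oxy)-13,14,15,16,17-pentanorlabd-11-ene (E/Z mixture)
Conditions: Ph3P(CH2OMe)Cl, KN(SiMe3)2, THF, 0 °C; then 18, 0 °C → rt
Reagents that add atoms: (methoxymethyl)triphenylphosphonium chloride, COC[P+](c1ccccc1)(c1ccccc1)c1ccccc1.[Cl-]
Why: Wittig reaction with the non-stabilised methoxymethylene ylide converts the hindered aldehyde into the enol ether, either alkene geometry serving equally.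

Step 14
Reactants: 19 (5S,8R,9S,10R)-12-methoxy-8-(TBS-oxy)-18,19-bis(TIPS-oxy)-13,14,15,16,17-pentanorlabd-11-ene (E/Z mixture)
Product: 20 (5S,8R,9S,10R)-8-(TBS-oxy)-18,19-bis(TIPS-oxy)-13,14,15,16,17-pentanorlabdan-12-al
Conditions: 1 M HCl, THF, 0 °C → rt
Reagents that add atoms: water, O
Why: Acid-catalysed enol ether hydrolysis (C-protonation, hydration of the oxocarbenium ion, loss of methanol) gives the one-carbon homologated aldehyde, and the hindered axial TBS ether and the neopentyl TIPS ethers should survive brief dilute acid.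

Step 15
Reactants: 20 (5S,8R,9S,10R)-8-(TBS-oxy)-18,19-bis(TIPS-oxy)-13,14,15,16,17-pentanorlabdan-12-al
Product: 21 (5S,8R,9S,10R,12E)-8-(TBS-oxy)-18,19-bis(TIPS-oxy)-15,17-dinorlabd-12-en-14-al
Conditions: Ph3P=C(Me)CHO, toluene, 90 °C
Reagents that add atoms: 2-(triphenylphosphoranylidene)propanal, CC(C=O)=P(c1ccccc1)(c1ccccc1)c1ccccc1
Why: Wittig reaction of the stabilised formyl ylide with the unbranched aldehyde gives the trisubstituted enal with E geometry at C12=C13, as expected for stabilised ylides.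

Step 16
Reactants: 21 (5S,8R,9S,10R,12E)-8-(TBS-oxy)-18,19-bis(TIPS-oxy)-15,17-dinorlabd-12-en-14-al
Product: 22 (5S,8R,9S,10R,12E)-8-(TBS-oxy)-18,19-bis(TIPS-oxy)-17-norlabda-12,14-diene
Conditions: Ph3PCH3Br, KN(SiMe3)2, THF, 0 °C; then 21, 0 °C → rt
Reagents that add atoms: methyltriphenylphosphonium bromide, C[P+](c1ccccc1)(c1ccccc1)c1ccccc1.[Br-]
Why: Wittig methylenation of the enal carbonyl forms C14=C15 and completes the E-1,3-diene without affecting the C12=C13 geometry.

Step 17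
Reactants: 22 (5S,8R,9S,10R,12E)-8-(TBS-oxy)-18,19-bis(TIPS-oxy)-17-norlabda-12,14-diene
Product: 23 (5S,8R,9S,10R,12E)-17-norlabda-12,14-diene-8,18,19-triol
Conditions: Bu4NF, THF, rt → 50 °C
Reagents that add atoms: none
Why: Fluoride-mediated desilylation removes the two TIPS ethers and the hindered axial TBS ether under non-acidic conditions that the diene tolerates.

Step 18
Reactants: 23 (5S,8R,9S,10R,12E)-17-norlabda-12,14-diene-8,18,19-triol
Product: 24 (5S,8R,9S,10R,12E)-8-hydroxy-17-norlabda-12,14-diene-18,19-diyl diacetate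
Conditions: Ac2O, pyridine, CH2Cl2, 0 °C → rt (no DMAP)
Reagents that add atoms: acetic anhydride, CC(=O)OC(C)=O
Why: Selective O-acetylation – the two primary hydroxyls react with Ac2O/pyridine, while the axial C8 hydroxyl, 1,3-diaxial to the C20 methyl and flanked by C9, should stay free.

Step 19
Reactants: 24 (5S,8R,9S,10R,12E)-8-hydroxy-17-norlabda-12,14-diene-18,19-diyl diacetate
Product: 25 (5S,9S,10R,12E)-8-oxo-17-norlabda-12,14-diene-18,19-diyl diacetate
Conditions: Dess–Martin periodinane, pyridine, CH2Cl2, 0 °C → rt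
Reagents that add atoms: none
Why: Dess–Martin oxidation of the hindered axial secondary alcohol (with relief of the 1,3-diaxial interaction) gives the C8 ketone, the pyridine buffer sparing the diene and the equatorial C9 substituent.

Step 20
Reactants: 25 (5S,9S,10R,12E)-8-oxo-17-norlabda-12,14-diene-18,19-diyl diacetate
Product: 26 (5S,9R,10S,12E)-labda-8(17),12,14-triene-18,19-diyl diacetate
Conditions: Zn, CH2Br2, TiCl4, THF, −40 → 5 °C (reagent preformed); then 25, CH2Cl2, 0 °C → rt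
Reagents that add atoms: dibromomethane, BrCBr
Why: Takai–Lombardo methylenation – the non-basic zinc/titanium methylene reagent converts ketones into 1,1-disubstituted alkenes in the presence of esters and does not enolise C9, so the acetates and the C9 configuration should be kept.

Compound list
1 | diethyl allylmalonate | C=CCC(C(=O)OCC)C(=O)OCC | starting material
2 | 5-chloropent-1-yne | C#CCCCCl | starting material
3 | diethyl 2-allyl-2-(pent-4-yn-1-yl)malonate | C=CCC(CCCC#C)(C(=O)OCC)C(=O)OCC | intermediate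
4 | 2-allyl-2-(pent-4-yn-1-yl)propane-1,3-diol | C=CCC(CCCC#C)(CO)CO | intermediate
5 | 4,4-bis[(triisopropylsilyloxy)methyl]non-1-en-8-yne | C=CCC(CCCC#C)(CO[Si](C(C)C)(C(C)C)C(C)C)CO[Si](C(C)C)(C(C)C)C(C)C | intermediate
6 | dimethyl[(1E)-2-methyl-6,6-bis(TIPS-oxymethyl)nona-1,8-dienyl]alane (not isolated) | C=CCC(CCC/C(C)=C/[Al](C)C)(CO[Si](C(C)C)(C(C)C)C(C)C)CO[Si](C(C)C)(C(C)C)C(C)C | intermediate
7 | methyl (2E)-3-methyl-7,7-bis[(triisopropylsilyloxy)methyl]deca-2,9-dienoate | C=CCC(CCC/C(C)=C/C(=O)OC)(CO[Si](C(C)C)(C(C)C)C(C)C)CO[Si](C(C)C)(C(C)C)C(C)C | intermediate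
8 | (2E)-3-methyl-7,7-bis[(triisopropylsilyloxy)methyl]deca-2,9-dienoic acid | C=CCC(CCC/C(C)=C/C(=O)O)(CO[Si](C(C)C)(C(C)C)C(C)C)CO[Si](C(C)C)(C(C)C)C(C)C | intermediate
9 | (R)-4-benzyl-2-oxazolidinone | O=C1OC[C@@H](Cc2ccccc2)N1 | starting material
10 | mixed anhydride of acid 8 with pivalic acid (not isolated) | C=CCC(CCC/C(C)=C/C(=O)OC(=O)C(C)(C)C)(CO[Si](C(C)C)(C(C)C)C(C)C)CO[Si](C(C)C)(C(C)C)C(C)C | intermediate
11 | (R)-4-benzyl-3-[(2E)-3-methyl-7,7-bis(TIPS-oxymethyl)deca-2,9-dienoyl]oxazolidin-2-one | O=C1OC[C@@H](Cc2ccccc2)N1C(=O)/C=C(\C)CCCC(CC=C)(CO[Si](C(C)C)(C(C)C)C(C)C)CO[Si](C(C)C)(C(C)C)C(C)C | intermediate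
12 | (E)-crotonaldehyde | C/C=C/C=O | starting material
13 | (R)-4-benzyl-3-[(2E,9E)-3-methyl-11-oxo-7,7-bis(TIPS-oxymethyl)undeca-2,9-dienoyl]oxazolidin-2-one | O=C1OC[C@@H](Cc2ccccc2)N1C(=O)/C=C(\C)CCCC(C/C=C/C=O)(CO[Si](C(C)C)(C(C)C)C(C)C)CO[Si](C(C)C)(C(C)C)C(C)C | intermediate
14 | (R)-4-benzyl-3-[(2E,8E,10E)-11-(TBS-oxy)-3-methyl-7,7-bis(TIPS-oxymethyl)undeca-2,8,10-trienoyl]oxazolidin-2-one (cycloaddition precursor) | O=C1OC[C@@H](Cc2ccccc2)N1C(=O)/C=C(\C)CCCC(/C=C/C=C/O[Si](C)(C)C(C)(C)C)(CO[Si](C(C)C)(C(C)C)C(C)C)CO[Si](C(C)C)(C(C)C)C(C)C | intermediate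
15 | (R)-4-benzyl-3-[(5S,8R,9S,10R)-8-(TBS-oxy)-18,19-bis(TIPS-oxy)-12,13,14,15,16,17-hexanorlabd-6-en-11-oyl]oxazolidin-2-one (trans-fused cycloadduct; H5 anti to C20; C11 and 8-OTBS cis to C20) | O=C1OC[C@@H](Cc2ccccc2)N1C(=O)[C@@H]3[C@H](O[Si](C)(C)C(C)(C)C)C=C[C@@H]4C(CO[Si](C(C)C)(C(C)C)C(C)C)(CO[Si](C(C)C)(C(C)C)C(C)C)CCC[C@@]34C | intermediate
16 | (R)-4-benzyl-3-[(5S,8R,9S,10R)-8-(TBS-oxy)-18,19-bis(TIPS-oxy)-12,13,14,15,16,17-hexanorlabdan-11-oyl]oxazolidin-2-one | O=C1OC[C@@H](Cc2ccccc2)N1C(=O)[C@@H]3[C@H](O[Si](C)(C)C(C)(C)C)CC[C@@H]4C(CO[Si](C(C)C)(C(C)C)C(C)C)(CO[Si](C(C)C)(C(C)C)C(C)C)CCC[C@@]34C | intermediate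
17 | (5S,8R,9R,10R)-8-(TBS-oxy)-18,19-bis(TIPS-oxy)-12,13,14,15,16,17-hexanorlabdan-11-ol | OC[C@@H]1[C@H](O[Si](C)(C)C(C)(C)C)CC[C@@H]2C(CO[Si](C(C)C)(C(C)C)C(C)C)(CO[Si](C(C)C)(C(C)C)C(C)C)CCC[C@@]12C | intermediate
18 | (5S,8R,9S,10R)-8-(TBS-oxy)-18,19-bis(TIPS-oxy)-12,13,14,15,16,17-hexanorlabdan-11-al | O=C[C@@H]1[C@H](O[Si](C)(C)C(C)(C)C)CC[C@@H]2C(CO[Si](C(C)C)(C(C)C)C(C)C)(CO[Si](C(C)C)(C(C)C)C(C)C)CCC[C@@]12C | intermediate
19 | (5S,8R,9S,10R)-12-methoxy-8-(TBS-oxy)-18,19-bis(TIPS-oxy)-13,14,15,16,17-pentanorlabd-11-ene, E/Z mixture | COC=C[C@@H]1[C@H](O[Si](C)(C)C(C)(C)C)CC[C@@H]2C(CO[Si](C(C)C)(C(C)C)C(C)C)(CO[Si](C(C)C)(C(C)C)C(C)C)CCC[C@@]12C | intermediate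
20 | (5S,8R,9S,10R)-8-(TBS-oxy)-18,19-bis(TIPS-oxy)-13,14,15,16,17-pentanorlabdan-12-al | O=CC[C@@H]1[C@H](O[Si](C)(C)C(C)(C)C)CC[C@@H]2C(CO[Si](C(C)C)(C(C)C)C(C)C)(CO[Si](C(C)C)(C(C)C)C(C)C)CCC[C@@]12C | intermediate
21 | (5S,8R,9S,10R,12E)-8-(TBS-oxy)-18,19-bis(TIPS-oxy)-15,17-dinorlabd-12-en-14-al | O=C/C(C)=C/C[C@@H]1[C@H](O[Si](C)(C)C(C)(C)C)CC[C@@H]2C(CO[Si](C(C)C)(C(C)C)C(C)C)(CO[Si](C(C)C)(C(C)C)C(C)C)CCC[C@@]12C | intermediate
22 | (5S,8R,9S,10R,12E)-8-(TBS-oxy)-18,19-bis(TIPS-oxy)-17-norlabda-12,14-diene | C=C/C(C)=C/C[C@@H]1[C@H](O[Si](C)(C)C(C)(C)C)CC[C@@H]2C(CO[Si](C(C)C)(C(C)C)C(C)C)(CO[Si](C(C)C)(C(C)C)C(C)C)CCC[C@@]12C | intermediate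
23 | (5S,8R,9S,10R,12E)-17-norlabda-12,14-diene-8,18,19-triol | C=C/C(C)=C/C[C@@H]1[C@H](O)CC[C@@H]2C(CO)(CO)CCC[C@@]12C | intermediate
24 | (5S,8R,9S,10R,12E)-8-hydroxy-17-norlabda-12,14-diene-18,19-diyl diacetate | C=C/C(C)=C/C[C@@H]1[C@H](O)CC[C@@H]2C(COC(C)=O)(COC(C)=O)CCC[C@@]12C | intermediate
25 | (5S,9S,10R,12E)-8-oxo-17-norlabda-12,14-diene-18,19-diyl diacetate | C=C/C(C)=C/C[C@@H]1C(=O)CC[C@@H]2C(COC(C)=O)(COC(C)=O)CCC[C@@]12C | intermediate
26 | (5S,9R,10S,12E)-labda-8(17),12,14-triene-18,19-diyl diacetate (CNP0129553.1) | C=C/C(C)=C/C[C@@H]1C(=C)CC[C@@H]2C(COC(C)=O)(COC(C)=O)CCC[C@@]12C | target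

Total step count: 20. Longest linear sequence: 20 steps (1 → 26).

Steps most likely to fail

Step 9. Bond formation at the fully substituted dienophile carbon C10 may be slow. Lewis-acid-induced loss of the silyl dienol ether (protodesilylation, intermolecular Mukaiyama–Michael addition) or erosion of facial control could then compete with ring closure. The fallback replaces auxiliary control by catalyst control with a milder, catalytic two-point-binding Lewis acid that tolerates silyl enol ethers. Acid 8 is coupled through mixed anhydride 10 with achiral oxazolidin-2-one to give 3-[(2E)-3-methyl-7,7-bis(TIPS-oxymethyl)deca-2,9-dienoyl]oxazolidin-2-one F1. Cross-metathesis with 12 gives 3-[(2E,9E)-3-methyl-11-oxo-7,7-bis(TIPS-oxymethyl)undeca-2,9-dienoyl]oxazolidin-2-one F2, and TBSOTf/Et3N gives 3-[(2E,8E,10E)-11-(TBS-oxy)-3-methyl-7,7-bis(TIPS-oxymethyl)undeca-2,8,10-trienoyl]oxazolidin-2-one F3. Cyclisation with catalytic [Cu(t-Bu-box)](SbF6)2 (divalent copper; t-Bu-box = 2,2'-isopropylidenebis(4-tert-butyl-2-oxazoline), the ligand antipode that leaves the Cα-Re face open in the square-planar chelate) in CH2Cl2 at rt should give 3-[(5S,8R,9S,10R)-8-(TBS-oxy)-18,19-bis(TIPS-oxy)-12,13,14,15,16,17-hexanorlabd-6-en-11-oyl]oxazolidin-2-one F4. Hydrogenation (H2, PtO2) gives 3-[(5S,8R,9S,10R)-8-(TBS-oxy)-18,19-bis(TIPS-oxy)-12,13,14,15,16,17-hexanorlabdan-11-oyl]oxazolidin-2-one F5, and LiBH4 reduction then delivers alcohol 17, where the route is rejoined.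

Step 11. In the very hindered imide (C9 lies between quaternary C10 and the silyloxy-bearing C8), hydride may attack the ring carbamate carbonyl and open the oxazolidinone instead of releasing the acyl group. The fallback sets out from 16 and cleaves with LiOH/H2O2 in THF/H2O at 0 °C, where hydroperoxide adds selectively to the exocyclic carbonyl. This gives (5S,8R,9S,10R)-8-(TBS-oxy)-18,19-bis(TIPS-oxy)-12,13,14,15,16,17-hexanorlabdan-11-oic acid F6 and the recovered auxiliary. Reduction of F6 with LiAlH4 in THF returns to alcohol 17.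

Step 20. Methylene transfer to the hindered, enolisable C8 ketone may stall, or the Lewis-acidic titanium species may isomerise the diene or strip acetate before olefination is complete. The fallback sets out from 25 and gives up the acetates for the olefination. Methanolysis (K2CO3, MeOH) gives (5S,9S,10R,12E)-18,19-dihydroxy-17-norlabda-12,14-dien-8-one F7. Wittig methylenation with excess Ph3P=CH2 (from Ph3PCH3Br and KN(SiMe3)2, THF, rt → 60 °C; the alkoxides are spectators) gives (5S,9R,10S,12E)-labda-8(17),12,14-triene-18,19-diol F8. Acetylation (Ac2O, pyridine, DMAP) rejoins the route at 26.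

Further compounds
F1 | step 9 | 3-[(2E)-3-methyl-7,7-bis(TIPS-oxymethyl)deca-2,9-dienoyl]oxazolidin-2-one | O=C1OCCN1C(=O)/C=C(\C)CCCC(CC=C)(CO[Si](C(C)C)(C(C)C)C(C)C)CO[Si](C(C)C)(C(C)C)C(C)C
F2 | step 9 | 3-[(2E,9E)-3-methyl-11-oxo-7,7-bis(TIPS-oxymethyl)undeca-2,9-dienoyl]oxazolidin-2-one | O=C1OCCN1C(=O)/C=C(\C)CCCC(C/C=C/C=O)(CO[Si](C(C)C)(C(C)C)C(C)C)CO[Si](C(C)C)(C(C)C)C(C)C
F3 | step 9 | 3-[(2E,8E,10E)-11-(TBS-oxy)-3-methyl-7,7-bis(TIPS-oxymethyl)undeca-2,8,10-trienoyl]oxazolidin-2-one | O=C1OCCN1C(=O)/C=C(\C)CCCC(/C=C/C=C/O[Si](C)(C)C(C)(C)C)(CO[Si](C(C)C)(C(C)C)C(C)C)CO[Si](C(C)C)(C(C)C)C(C)C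
F4 | step 9 | 3-[(5S,8R,9S,10R)-8-(TBS-oxy)-18,19-bis(TIPS-oxy)-12,13,14,15,16,17-hexanorlabd-6-en-11-oyl]oxazolidin-2-one | O=C1OCCN1C(=O)[C@@H]2[C@H](O[Si](C)(C)C(C)(C)C)C=C[C@@H]3C(CO[Si](C(C)C)(C(C)C)C(C)C)(CO[Si](C(C)C)(C(C)C)C(C)C)CCC[C@@]23C
F5 | step 9 | 3-[(5S,8R,9S,10R)-8-(TBS-oxy)-18,19-bis(TIPS-oxy)-12,13,14,15,16,17-hexanorlabdan-11-oyl]oxazolidin-2-one | O=C1OCCN1C(=O)[C@@H]2[C@H](O[Si](C)(C)C(C)(C)C)CC[C@@H]3C(CO[Si](C(C)C)(C(C)C)C(C)C)(CO[Si](C(C)C)(C(C)C)C(C)C)CCC[C@@]23C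
F6 | step 11 | (5S,8R,9S,10R)-8-(TBS-oxy)-18,19-bis(TIPS-oxy)-12,13,14,15,16,17-hexanorlabdan-11-oic acid | OC(=O)[C@@H]1[C@H](O[Si](C)(C)C(C)(C)C)CC[C@@H]2C(CO[Si](C(C)C)(C(C)C)C(C)C)(CO[Si](C(C)C)(C(C)C)C(C)C)CCC[C@@]12C
F7 | step 20 | (5S,9S,10R,12E)-18,19-dihydroxy-17-norlabda-12,14-dien-8-one | C=C/C(C)=C/C[C@@H]1C(=O)CC[C@@H]2C(CO)(CO)CCC[C@@]12C
F8 | step 20 | (5S,9R,10S,12E)-labda-8(17),12,14-triene-18,19-diol | C=C/C(C)=C/C[C@@H]1C(=C)CC[C@@H]2C(CO)(CO)CCC[C@@]12C
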